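**Retrosynthetic overview**
1. 25 ⇐ 24 by fluoride removal of three silyl ethers; 24 ⇐ 22 + 2-methylbut-2-ene by cross-metathesis (prenyl terminus).
2. C4–C5: Brown allylation of enal 19 (Re face, 5R); 19 ⇐ 17 + methacrolein by E-selective cross-metathesis (C6=C7).
3. The only ring, the oxirane, comes from a hydroxyl-directed, matched Sharpless epoxidation of dienol 15, after the C8–C9 bond is made and before the left half is grown.
4. Key bond C8–C9: intermolecular carbonyl allylation of the C9–C16 enal 11 with B-allyldiisopinocampheylborane (Si face, 9S).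
5. 11 ⇐ nerol: O-silylation, remote epoxidation and periodate cleavage to the C11 aldehyde, two-carbon Wittig, α-iodination, Stille hydroxymethylation, O-silylation.

Assumption: locants C1–C16 are those of the target main chain (C1 = isopropylidene CH3, C16 = CH2OH of the Z-allylic alcohol), so the target is (5R,6E,9S,10S,11S,14Z); (tributylstannyl)methanol and both antipodes of Ipc2BOMe are taken as catalogue chemicals.

**Route**

Step 1
Reactants: 1 nerol, (2Z)-3,7-dimethylocta-2,6-dien-1-ol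
Product: 2 tert-butyl{[(2Z)-3,7-dimethylocta-2,6-dien-1-yl]oxy}diphenylsilane
Conditions: t-BuPh2SiCl, imidazole, DMF, 0 °C → rt
Reagents that add atoms: tert-butyl(chloro)diphenylsilane, CC(C)(C)[Si](Cl)(c1ccccc1)c1ccccc1
Why: Standard silylation of a primary alcohol gives an acid- and base-robust ether that carries C16–O to the last step.

Step 2
Reactants: 2 neryl silyl ether
Product: 3 tert-butyl{[(2Z)-5-(3,3-dimethyloxiran-2-yl)-3-methylpent-2-en-1-yl]oxy}diphenylsilane (racemic)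
Conditions: mCPBA (1.05 equiv), CH2Cl2, −20 → 0 °C
Reagents that add atoms: 3-chloroperoxybenzoic acid, OOC(=O)c1cccc(Cl)c1
Why: Prilezhaev epoxidation picks the remote, more electron-rich trisubstituted alkene over the one deactivated by the allylic silyloxy group; the new stereocentre is racemic and is destroyed in step 3.

Step 3
Reactants: 3 racemic epoxide
Product: 5 (4Z)-6-[(tert-butyldiphenylsilyl)oxy]-4-methylhex-4-enal, via glycol 4 (not isolated)
Conditions: H5IO6 (1.2 equiv), THF–H2O, 0 °C → rt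
Reagents that add atoms: water, O (its oxygen sits on the tertiary carbinol of 4 and leaves with acetone)
Why: Acid-mediated epoxide hydrolysis followed in the same pot by Malaprade glycol cleavage gives the C11 aldehyde and leaves the Z-alkene and silyl ether untouched.

Step 4
Reactants: 5 aldehyde; 6 (triphenylphosphoranylidene)acetaldehyde
Product: 7 (2E,6Z)-8-[(tert-butyldiphenylsilyl)oxy]-6-methylocta-2,6-dienal
Conditions: toluene, 80 °C
Reagents that add atoms: none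
Why: Wittig olefination with a formyl-stabilised ylide adds C9–C10 and gives the (E)-enal.

Step 5
Reactants: 7 enal
Product: 8 (2Z,6Z)-8-[(tert-butyldiphenylsilyl)oxy]-2-iodo-6-methylocta-2,6-dienal
Conditions: iodine (1.5 equiv), pyridine–CH2Cl2 (1:1), DMAP (cat.), 0 °C → rt, dark
Reagents that add atoms: iodine, I-I
Why: Johnson-type α-iodination (pyridine conjugate addition, α-iodination, E1cB loss of pyridine) gives the thermodynamic (Z)-α-iodoenal, with iodine cis to the chain and CHO trans.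

Step 6
Reactants: 8 α-iodoenal; 9 (tributylstannyl)methanol
Product: 10 (2E,6Z)-8-[(tert-butyldiphenylsilyl)oxy]-2-(hydroxymethyl)-6-methylocta-2,6-dienal
Conditions: Pd(PPh3)4 (5 mol %), 1,4-dioxane, 85 °C
Reagents that add atoms: none
Why: Kosugi–Migita–Stille coupling transfers the hydroxymethyl group with retention of alkene geometry, so the future oxirane CH2OH is cis to the chain and the C9 aldehyde trans.

Step 7
Reactants: 10 hydroxymethyl enal
Product: 11 (2E,6Z)-2-{[(tert-butyldimethylsilyl)oxy]methyl}-8-[(tert-butyldiphenylsilyl)oxy]-6-methylocta-2,6-dienal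
Conditions: t-BuMe2SiCl, imidazole, CH2Cl2, 0 °C
Reagents that add atoms: tert-butyl(chloro)dimethylsilane, CC(C)(C)[Si](C)(C)Cl
Why: Silylation caps the primary allylic hydroxyl so that only the C9 carbinol made next can direct the epoxidation.

Step 8 (key step)
Reactants: 11 enal (C9–C16 fragment); 12 allylmagnesium bromide
Product: 15 (4S,5E,9Z)-5-{[(tert-butyldimethylsilyl)oxy]methyl}-11-[(tert-butyldiphenylsilyl)oxy]-9-methylundeca-1,5,9-trien-4-ol, via B-allyldiisopinocampheylborane 13 (not isolated), via diisopinocampheylborinate 14 (not isolated)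
Conditions: (−)-Ipc2BOMe, CH2=CHCH2MgBr, Et2O, 0 °C → rt; then 11, −78 °C; then aq. NaOH, 30% H2O2, 0 °C → rt
Reagents that add atoms: (−)-B-methoxydiisopinocampheylborane from (+)-α-pinene, COB([C@@H]1C[C@@H]2C[C@H]([C@H]1C)C2(C)C)[C@@H]1C[C@@H]2C[C@H]([C@H]1C)C2(C)C (its boryl unit is carried by 13 and 14 only)
Why: Brown asymmetric allylboration (carbonyl allylation) delivers allyl through a chair Zimmerman–Traxler transition state to the Si face of the enal, forming C8–C9 and setting C9 as S under reagent control.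

Step 9
Reactants: 15 dienol
Product: 16 (1S)-1-[(2S,3S)-2-{[(tert-butyldimethylsilyl)oxy]methyl}-3-{(3Z)-5-[(tert-butyldiphenylsilyl)oxy]-3-methylpent-3-en-1-yl}oxiran-2-yl]but-3-en-1-ol
Conditions: Ti(OiPr)4 (20 mol %), (+)-diisopropyl (2R,3R)-tartrate (24 mol %), t-BuOOH (2 equiv, decane), molecular sieves 4 Å, CH2Cl2, −20 °C
Reagents that add atoms: tert-butyl hydroperoxide, CC(C)(C)OO
Why: Sharpless asymmetric epoxidation in its matched sense: the titanium tartrate bound to the C9 hydroxyl epoxidises only the allylic C10=C11 alkene and gives the anti (erythro) epoxy alcohol, (10S,11S), while the minor 9R antipode reacts slowly and is left behind.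

Step 10
Reactants: 16 epoxy alcohol
Product: 17 triethylsilyl ether of 16 at the secondary hydroxyl (carbinol carbon 1S; oxirane now labelled 2R,3S only through the change in CIP priority)
Conditions: Et3SiCl, imidazole, DMAP (cat.), CH2Cl2, 0 °C → rt
Reagents that add atoms: chlorotriethylsilane, CC[Si](Cl)(CC)CC
Why: Mild, non-Lewis-acidic silylation masks the C9 hydroxyl so that it cannot quench the second allylborane or trigger Payne-type chemistry.

Step 11
Reactants: 17 terminal alkene; 18 methacrolein (2-methylprop-2-enal)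
Product: 19 (2E,5S)-5-[(2R,3S)-2-{[(tert-butyldimethylsilyl)oxy]methyl}-3-{(3Z)-5-[(tert-butyldiphenylsilyl)oxy]-3-methylpent-3-en-1-yl}oxiran-2-yl]-2-methyl-5-[(triethylsilyl)oxy]pent-2-enal
Conditions: second-generation Hoveyda–Grubbs catalyst RuCl2(H2IMes)(=CH-C6H4-2-OiPr) (5 mol %), methacrolein (10 equiv), CH2Cl2, 40 °C
Reagents that add atoms: none
Why: Olefin cross-metathesis of the only monosubstituted alkene with methacrolein gives the thermodynamic (E)-trisubstituted enal (C6=C7), and the trisubstituted alkene and oxirane are spectators.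

Step 12
Reactants: 19 enal; 12 allylmagnesium bromide
Product: 22 (4R,5E,8S)-8-[(2R,3S)-2-{[(tert-butyldimethylsilyl)oxy]methyl}-3-{(3Z)-5-[(tert-butyldiphenylsilyl)oxy]-3-methylpent-3-en-1-yl}oxiran-2-yl]-5-methyl-8-[(triethylsilyl)oxy]octa-1,5-dien-4-ol, via ent-B-allyldiisopinocampheylborane 20 (not isolated), via diisopinocampheylborinate 21 (not isolated)
Conditions: (+)-Ipc2BOMe, CH2=CHCH2MgBr, Et2O, 0 °C → rt; then 19, −78 °C; then aq. NaOH, 30% H2O2, 0 °C
Reagents that add atoms: (+)-B-methoxydiisopinocampheylborane from (−)-α-pinene, COB([C@H]1C[C@H]2C[C@@H]([C@@H]1C)C2(C)C)[C@H]1C[C@H]2C[C@@H]([C@@H]1C)C2(C)C (its boryl unit is carried by 20 and 21 only)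
Why: Brown allylboration with the antipodal reagent adds allyl to the Re face of the α-methyl enal under reagent control, forming C4–C5 and setting C5 as R irrespective of the remote stereocentres; the oxirane is inert to the allylborane at −78 °C.

Step 13
Reactants: 22 homoallylic alcohol; 23 2-methylbut-2-ene
Product: 24 (1S,3E,5R)-1-[(2R,3S)-2-{[(tert-butyldimethylsilyl)oxy]methyl}-3-{(3Z)-5-[(tert-butyldiphenylsilyl)oxy]-3-methylpent-3-en-1-yl}oxiran-2-yl]-4,8-dimethyl-1-[(triethylsilyl)oxy]nona-3,7-dien-5-ol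
Conditions: second-generation Grubbs catalyst RuCl2(H2IMes)(PCy3)(=CHPh) (5 mol %), 2-methylbut-2-ene/CH2Cl2, 40 °C, sealed tube
Reagents that add atoms: none
Why: Cross-metathesis with 2-methylbut-2-ene exchanges the terminal CH2 for an isopropylidene unit, giving the prenyl terminus without touching the trisubstituted alkenes or the free C5 hydroxyl.

Step 14
Reactants: 24 tris-silyl ether
Product: 25 (2Z)-5-[(2S,3S)-3-[(1S,3E,5R)-1,5-dihydroxy-4,8-dimethylnona-3,7-dien-1-yl]-3-(hydroxymethyl)oxiran-2-yl]-3-methylpent-2-en-1-ol (target)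
Conditions: Bu4NF, AcOH (1:1, 6 equiv), THF, 0 °C → rt
Reagents that add atoms: none
Why: Acetic-acid-buffered fluoride cleaves all three Si–O bonds without acid, and the tertiary oxirane carbon resists Payne-type attack by the neighbouring alkoxides.

**Compound list**

1 | nerol, (2Z)-3,7-dimethylocta-2,6-dien-1-ol | CC(C)=CCC/C(C)=C\CO | starting material
2 | tert-butyl{[(2Z)-3,7-dimethylocta-2,6-dien-1-yl]oxy}diphenylsilane | CC(C)=CCC/C(C)=C\CO[Si](c1ccccc1)(c1ccccc1)C(C)(C)C | intermediate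
3 | tert-butyl{[(2Z)-5-(3,3-dimethyloxiran-2-yl)-3-methylpent-2-en-1-yl]oxy}diphenylsilane (racemic) | CC1(C)OC1CC/C(C)=C\CO[Si](c1ccccc1)(c1ccccc1)C(C)(C)C | intermediate
4 | (6Z)-8-[(tert-butyldiphenylsilyl)oxy]-2,6-dimethyloct-6-ene-2,3-diol (racemic, not isolated) | CC(C)(O)C(O)CC/C(C)=C\CO[Si](c1ccccc1)(c1ccccc1)C(C)(C)C | intermediate
5 | (4Z)-6-[(tert-butyldiphenylsilyl)oxy]-4-methylhex-4-enal | O=CCC/C(C)=C\CO[Si](c1ccccc1)(c1ccccc1)C(C)(C)C | intermediate
6 | (triphenylphosphoranylidene)acetaldehyde | O=CC=P(c1ccccc1)(c1ccccc1)c1ccccc1 | starting material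
7 | (2E,6Z)-8-[(tert-butyldiphenylsilyl)oxy]-6-methylocta-2,6-dienal | O=C/C=C/CC/C(C)=C\CO[Si](c1ccccc1)(c1ccccc1)C(C)(C)C | intermediate
8 | (2Z,6Z)-8-[(tert-butyldiphenylsilyl)oxy]-2-iodo-6-methylocta-2,6-dienal | O=C/C(I)=C/CC/C(C)=C\CO[Si](c1ccccc1)(c1ccccc1)C(C)(C)C | intermediate
9 | (tributylstannyl)methanol | OC[Sn](CCCC)(CCCC)CCCC | starting material
10 | (2E,6Z)-8-[(tert-butyldiphenylsilyl)oxy]-2-(hydroxymethyl)-6-methylocta-2,6-dienal | O=C/C(CO)=C/CC/C(C)=C\CO[Si](c1ccccc1)(c1ccccc1)C(C)(C)C | intermediate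
11 | (2E,6Z)-2-{[(tert-butyldimethylsilyl)oxy]methyl}-8-[(tert-butyldiphenylsilyl)oxy]-6-methylocta-2,6-dienal | O=C/C(CO[Si](C)(C)C(C)(C)C)=C/CC/C(C)=C\CO[Si](c1ccccc1)(c1ccccc1)C(C)(C)C | intermediate
12 | allylmagnesium bromide | C=CC[Mg]Br | starting material
13 | allylbis[(1R,2S,3R,5R)-2,6,6-trimethylbicyclo[3.1.1]hept-3-yl]borane, (+)-α-pinene series (not isolated) | C=CCB([C@@H]1C[C@@H]2C[C@H]([C@H]1C)C2(C)C)[C@@H]1C[C@@H]2C[C@H]([C@H]1C)C2(C)C | intermediate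
14 | O-diisopinocampheylboryl derivative (borinate) of 15 (not isolated) | C=CC[C@H](OB([C@@H]1C[C@@H]2C[C@H]([C@H]1C)C2(C)C)[C@@H]1C[C@@H]2C[C@H]([C@H]1C)C2(C)C)/C(CO[Si](C)(C)C(C)(C)C)=C/CC/C(C)=C\CO[Si](c1ccccc1)(c1ccccc1)C(C)(C)C | intermediate
15 | (4S,5E,9Z)-5-{[(tert-butyldimethylsilyl)oxy]methyl}-11-[(tert-butyldiphenylsilyl)oxy]-9-methylundeca-1,5,9-trien-4-ol | C=CC[C@H](O)/C(CO[Si](C)(C)C(C)(C)C)=C/CC/C(C)=C\CO[Si](c1ccccc1)(c1ccccc1)C(C)(C)C | intermediate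
16 | (1S)-1-[(2S,3S)-2-{[(tert-butyldimethylsilyl)oxy]methyl}-3-{(3Z)-5-[(tert-butyldiphenylsilyl)oxy]-3-methylpent-3-en-1-yl}oxiran-2-yl]but-3-en-1-ol | C=CC[C@H](O)[C@]1(CO[Si](C)(C)C(C)(C)C)O[C@H]1CC/C(C)=C\CO[Si](c1ccccc1)(c1ccccc1)C(C)(C)C | intermediate
17 | triethylsilyl ether of 16: (1S)-1-[(2R,3S)-oxiran-2-yl]but-3-en-1-yl triethylsilyl ether with the same oxirane substituents | C=CC[C@H](O[Si](CC)(CC)CC)[C@]1(CO[Si](C)(C)C(C)(C)C)O[C@H]1CC/C(C)=C\CO[Si](c1ccccc1)(c1ccccc1)C(C)(C)C | intermediate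
18 | methacrolein, 2-methylprop-2-enal | CC(=C)C=O | starting material
19 | (2E,5S)-5-[(2R,3S)-2-{[(tert-butyldimethylsilyl)oxy]methyl}-3-{(3Z)-5-[(tert-butyldiphenylsilyl)oxy]-3-methylpent-3-en-1-yl}oxiran-2-yl]-2-methyl-5-[(triethylsilyl)oxy]pent-2-enal | O=C/C(C)=C/C[C@H](O[Si](CC)(CC)CC)[C@]1(CO[Si](C)(C)C(C)(C)C)O[C@H]1CC/C(C)=C\CO[Si](c1ccccc1)(c1ccccc1)C(C)(C)C | intermediate
20 | allylbis[(1S,2R,3S,5S)-2,6,6-trimethylbicyclo[3.1.1]hept-3-yl]borane, (−)-α-pinene series (not isolated) | C=CCB([C@H]1C[C@H]2C[C@@H]([C@@H]1C)C2(C)C)[C@H]1C[C@H]2C[C@@H]([C@@H]1C)C2(C)C | intermediate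
21 | O-diisopinocampheylboryl derivative (borinate) of 22 (not isolated) | C=CC[C@@H](OB([C@H]1C[C@H]2C[C@@H]([C@@H]1C)C2(C)C)[C@H]1C[C@H]2C[C@@H]([C@@H]1C)C2(C)C)/C(C)=C/C[C@H](O[Si](CC)(CC)CC)[C@]1(CO[Si](C)(C)C(C)(C)C)O[C@H]1CC/C(C)=C\CO[Si](c1ccccc1)(c1ccccc1)C(C)(C)C | intermediate
22 | (4R,5E,8S)-8-[(2R,3S)-2-{[(tert-butyldimethylsilyl)oxy]methyl}-3-{(3Z)-5-[(tert-butyldiphenylsilyl)oxy]-3-methylpent-3-en-1-yl}oxiran-2-yl]-5-methyl-8-[(triethylsilyl)oxy]octa-1,5-dien-4-ol | C=CC[C@@H](O)/C(C)=C/C[C@H](O[Si](CC)(CC)CC)[C@]1(CO[Si](C)(C)C(C)(C)C)O[C@H]1CC/C(C)=C\CO[Si](c1ccccc1)(c1ccccc1)C(C)(C)C | intermediate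
23 | 2-methylbut-2-ene | CC=C(C)C | starting material
24 | (1S,3E,5R)-1-[(2R,3S)-2-{[(tert-butyldimethylsilyl)oxy]methyl}-3-{(3Z)-5-[(tert-butyldiphenylsilyl)oxy]-3-methylpent-3-en-1-yl}oxiran-2-yl]-4,8-dimethyl-1-[(triethylsilyl)oxy]nona-3,7-dien-5-ol | CC(C)=CC[C@@H](O)/C(C)=C/C[C@H](O[Si](CC)(CC)CC)[C@]1(CO[Si](C)(C)C(C)(C)C)O[C@H]1CC/C(C)=C\CO[Si](c1ccccc1)(c1ccccc1)C(C)(C)C | intermediate
25 | (2Z)-5-[(2S,3S)-3-[(1S,3E,5R)-1,5-dihydroxy-4,8-dimethylnona-3,7-dien-1-yl]-3-(hydroxymethyl)oxiran-2-yl]-3-methylpent-2-en-1-ol | CC(C)=CC[C@@H](O)/C(C)=C/C[C@H](O)[C@]1(CO)O[C@H]1CC/C(C)=C\CO | target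

**Summary**

Total step count: 14. Longest linear sequence: 14 steps (1 → 25); all other inputs are bought.

Steps most likely to fail, with fallbacks:

Step 6 (slow sp3 tin-to-palladium transfer onto a heat-sensitive α-iodoenal). The fallback leaves the route at 5 and rejoins it at 11 without tin or iodine. Morita–Baylis–Hillman reaction of 5 with methyl acrylate (DABCO, MeOH, rt) gives racemic methyl (6Z)-8-[(tert-butyldiphenylsilyl)oxy]-3-hydroxy-6-methyl-2-methylideneoct-6-enoate F1. Ac2O, pyridine and DMAP give the acetate methyl (6Z)-3-acetoxy-8-[(tert-butyldiphenylsilyl)oxy]-6-methyl-2-methylideneoct-6-enoate F2. DABCO (THF, 65 °C) effects the SN2′–SN2′ acetoxy shift to the thermodynamic methyl (2E,6Z)-2-(acetoxymethyl)-8-[(tert-butyldiphenylsilyl)oxy]-6-methylocta-2,6-dienoate F3, with the ester trans to the chain. K2CO3 in MeOH at 0 °C gives methyl (2E,6Z)-8-[(tert-butyldiphenylsilyl)oxy]-2-(hydroxymethyl)-6-methylocta-2,6-dienoate F4. t-BuMe2SiCl and imidazole give methyl (2E,6Z)-2-{[(tert-butyldimethylsilyl)oxy]methyl}-8-[(tert-butyldiphenylsilyl)oxy]-6-methylocta-2,6-dienoate F5. i-Bu2AlH (CH2Cl2, −78 °C) gives (2Z,6Z)-2-{[(tert-butyldimethylsilyl)oxy]methyl}-8-[(tert-butyldiphenylsilyl)oxy]-6-methylocta-2,6-dien-1-ol F6, and MnO2 (CH2Cl2) oxidises it to 11.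

Step 9 (titanium-mediated opening of the 2,2-disubstituted oxirane carbon, or incomplete diastereocontrol on the secondary carbinol). The fallback leaves at 11 and rejoins at 16, forming the oxirane before the C8–C9 bond. Luche reduction of 11 (NaBH4, CeCl3·7H2O, MeOH, 0 °C) gives the allylic alcohol (2Z,6Z)-2-{[(tert-butyldimethylsilyl)oxy]methyl}-8-[(tert-butyldiphenylsilyl)oxy]-6-methylocta-2,6-dien-1-ol F6. Sharpless epoxidation of this primary alcohol (Ti(OiPr)4, (+)-diethyl (2R,3R)-tartrate, t-BuOOH, molecular sieves 4 Å, −20 °C), the most dependable substrate class and the same face as needed, gives [(2R,3S)-2-{[(tert-butyldimethylsilyl)oxy]methyl}-3-{(3Z)-5-[(tert-butyldiphenylsilyl)oxy]-3-methylpent-3-en-1-yl}oxiran-2-yl]methanol F7. Dess–Martin periodinane (NaHCO3, CH2Cl2) gives (2R,3S)-2-{[(tert-butyldimethylsilyl)oxy]methyl}-3-{(3Z)-5-[(tert-butyldiphenylsilyl)oxy]-3-methylpent-3-en-1-yl}oxirane-2-carbaldehyde F8, whose α-carbon is quaternary and cannot epimerise. Allylboration with 13 at −78 °C (Si face, reagent control) passes through the diisopinocampheylborinate of 16 F9, and oxidative work-up gives 16.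

Step 11 (cross-metathesis with the polymerisation-prone, slow partner methacrolein). The fallback leaves at 17 and rejoins at 19 by the classical terpenoid sequence. Cross-metathesis of 17 with 2-methylbut-2-ene (second-generation Grubbs catalyst, 40 °C) gives the prenyl analogue of 17, triethyl{[(1S)-4-methyl-1-[(2R,3S)-oxiran-2-yl]pent-3-en-1-yl]oxy}silane with the oxirane substituents of 17 F10. SeO2 (cat.) and t-BuOOH (CH2Cl2, rt) oxidise the (E)-methyl of this electron-rich terminal alkene (the other alkene is deactivated by its allylic silyloxy group) to (2E,5S)-5-[(2R,3S)-2-{[(tert-butyldimethylsilyl)oxy]methyl}-3-{(3Z)-5-[(tert-butyldiphenylsilyl)oxy]-3-methylpent-3-en-1-yl}oxiran-2-yl]-2-methyl-5-[(triethylsilyl)oxy]pent-2-en-1-ol F11, and MnO2 gives 19.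

**Further compounds**

F1 | step 6 | methyl (6Z)-8-[(tert-butyldiphenylsilyl)oxy]-3-hydroxy-6-methyl-2-methylideneoct-6-enoate (racemic) | COC(=O)C(=C)C(O)CC/C(C)=C\CO[Si](c1ccccc1)(c1ccccc1)C(C)(C)C
F2 | step 6 | methyl (6Z)-3-acetoxy-8-[(tert-butyldiphenylsilyl)oxy]-6-methyl-2-methylideneoct-6-enoate (racemic) | COC(=O)C(=C)C(OC(C)=O)CC/C(C)=C\CO[Si](c1ccccc1)(c1ccccc1)C(C)(C)C
F3 | step 6 | methyl (2E,6Z)-2-(acetoxymethyl)-8-[(tert-butyldiphenylsilyl)oxy]-6-methylocta-2,6-dienoate | COC(=O)/C(COC(C)=O)=C/CC/C(C)=C\CO[Si](c1ccccc1)(c1ccccc1)C(C)(C)C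
F4 | step 6 | methyl (2E,6Z)-8-[(tert-butyldiphenylsilyl)oxy]-2-(hydroxymethyl)-6-methylocta-2,6-dienoate | COC(=O)/C(CO)=C/CC/C(C)=C\CO[Si](c1ccccc1)(c1ccccc1)C(C)(C)C
F5 | step 6 | methyl (2E,6Z)-2-{[(tert-butyldimethylsilyl)oxy]methyl}-8-[(tert-butyldiphenylsilyl)oxy]-6-methylocta-2,6-dienoate | COC(=O)/C(CO[Si](C)(C)C(C)(C)C)=C/CC/C(C)=C\CO[Si](c1ccccc1)(c1ccccc1)C(C)(C)C
F6 | step 6 | (2Z,6Z)-2-{[(tert-butyldimethylsilyl)oxy]methyl}-8-[(tert-butyldiphenylsilyl)oxy]-6-methylocta-2,6-dien-1-ol | OC/C(CO[Si](C)(C)C(C)(C)C)=C/CC/C(C)=C\CO[Si](c1ccccc1)(c1ccccc1)C(C)(C)C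
F7 | step 9 | [(2R,3S)-2-{[(tert-butyldimethylsilyl)oxy]methyl}-3-{(3Z)-5-[(tert-butyldiphenylsilyl)oxy]-3-methylpent-3-en-1-yl}oxiran-2-yl]methanol | OC[C@]1(CO[Si](C)(C)C(C)(C)C)O[C@H]1CC/C(C)=C\CO[Si](c1ccccc1)(c1ccccc1)C(C)(C)C
F8 | step 9 | (2R,3S)-2-{[(tert-butyldimethylsilyl)oxy]methyl}-3-{(3Z)-5-[(tert-butyldiphenylsilyl)oxy]-3-methylpent-3-en-1-yl}oxirane-2-carbaldehyde | O=C[C@]1(CO[Si](C)(C)C(C)(C)C)O[C@H]1CC/C(C)=C\CO[Si](c1ccccc1)(c1ccccc1)C(C)(C)C
F9 | step 9 | O-diisopinocampheylboryl derivative (borinate) of 16 | C=CC[C@H](OB([C@@H]1C[C@@H]2C[C@H]([C@H]1C)C2(C)C)[C@@H]1C[C@@H]2C[C@H]([C@H]1C)C2(C)C)[C@]1(CO[Si](C)(C)C(C)(C)C)O[C@H]1CC/C(C)=C\CO[Si](c1ccccc1)(c1ccccc1)C(C)(C)C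
F10 | step 11 | prenyl analogue of 17: triethyl{[(1S)-4-methyl-1-[(2R,3S)-oxiran-2-yl]pent-3-en-1-yl]oxy}silane with the oxirane substituents of 17 | CC(C)=CC[C@H](O[Si](CC)(CC)CC)[C@]1(CO[Si](C)(C)C(C)(C)C)O[C@H]1CC/C(C)=C\CO[Si](c1ccccc1)(c1ccccc1)C(C)(C)C
F11 | step 11 | (2E,5S)-5-[(2R,3S)-2-{[(tert-butyldimethylsilyl)oxy]methyl}-3-{(3Z)-5-[(tert-butyldiphenylsilyl)oxy]-3-methylpent-3-en-1-yl}oxiran-2-yl]-2-methyl-5-[(triethylsilyl)oxy]pent-2-en-1-ol | OC/C(C)=C/C[C@H](O[Si](CC)(CC)CC)[C@]1(CO[Si](C)(C)C(C)(C)C)O[C@H]1CC/C(C)=C\CO[Si](c1ccccc1)(c1ccccc1)C(C)(C)C
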